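The ratio I reckon with is wasted partner over used partner. Each turn of either useful step takes one partner and one substrate, so substrate gone counts as partner used, and the charged c(partner) stands at 60.0 % on the percent scale of the readings, less than the two substrates together, which makes partner the limiting reagent.

| flask | left-handed substrate | right-handed substrate | partner | catalyst | remark | time |
|---|---|---|---|---|---|---|
| blue | 1.5 M | 1.5 M | 1.2 equiv | 2.4 mol% | run made earlier |  |
| violet | 1.5 M | 1.5 M | 1.2 equiv | 5.7 mol% | run made earlier |  |
| Tuesday's | 1.5 M | 1.5 M | 1.20 equiv | 2 mol% |  | 40 min |
| Sunday's | 1.5 M | 1.5 M | 1.20 equiv | 4 mol% |  | 40 min |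

| run | time / min | right-handed substrate / % | left-handed substrate / % |
|---|---|---|---|
| blue | 2.50 | 36.2 | 19.3 |
| blue | 3.00 | 36.7 | 19.1 |
| blue | 5.00 | 35.8 | 18.0 |
| blue | 8.00 | 35.0 | 18.1 |
| blue | 12.0 | 34.6 | 18.3 |
| blue | 20.0 | 35.9 | 17.2 |
| blue | 30.0 | 35.2 | 17.5 |
| violet | 1.50 | 33.3 | 15.1 |
| violet | 4.00 | 32.7 | 13.1 |
| violet | 8.00 | 32.3 | 13.4 |
| violet | 12.0 | 32.2 | 13.6 |
| violet | 15.0 | 33.0 | 13.7 |
| violet | 20.0 | 32.5 | 12.1 |
| violet | 30.0 | 32.3 | 13.7 |

(readings scatter by 0.5 percentage points)

- catalyst is single-handed; left-handed substrate and right-handed substrate are mirror images of each other, charged as a racemate, each of them at the stated concentration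
- steps under discussion: catalyst <-> dormant form; partner + catalyst + left-handed substrate -> catalyst + left-handed product; partner + catalyst + right-handed substrate -> catalyst + right-handed product; partner -> decomposed reagent; 2 partner -> homo dimer
- an excess is below zero if the other one leads

- the winner by excess of right-handed substrate over left-handed substrate among what is left of the two; "neither" if no more than 2 percentage points parts them (Tuesday's / Sunday's / neither)
- excess of right-handed substrate over left-handed substrate among what is left of the two at the end, Tuesday's
- excess of right-handed substrate over left-handed substrate among what is left of the two at the end, Sunday's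

Over their last four readings, which stand level within the scatter, blue has used 47.0 % of the substrates and violet 54.2 %, and since I take that level to mean the partner has come to its end, so that whatever of the pool was not used counts as wasted, the ratio reads 0.275 in blue and a smaller 0.107 in violet. Catalyst stands in both useful steps and in neither of the two partner losses, so at these equal charges of substrates and partner I expect the ratio to fall inversely with loading, and ratio times loading reads 0.66 mol% in blue and 0.61 mol% in violet. I carry their mean, 0.63 mol%, as the waste number, wasted over used partner times catalyst loading.

Tuesday's looks nearly like blue, but at 2 mol% against 2.4 mol% its ratio becomes 0.315, larger than blue's, so by my reckoning it stops with less used than blue, at 45.6 %, and since blue stands level from 8.00 min on, I take 40 min as past that stop. Sunday's, at 4 mol%, gets 0.158 and stops at 51.8 %. Excess read on the line through blue's 32.9 % and violet's 42.0 % gives me 31.0 % for Tuesday's and 38.9 % for Sunday's, which part by 7.9 percentage points, more than the margin.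

The forecast, a little below me on both, says Sunday's, with 30.2 % and 38 %, and argues that “More catalyst wins the race against partner loss”.

The flasks give Sunday's, with 31.8 % for Tuesday's and 39.5 % for Sunday's.

    catalyst ⇌ dormant form (K = 2.70, k = 0.0360 /s)
    partner + catalyst + left-handed substrate → catalyst + left-handed product (k = 0.930 /M²/s)
    partner + catalyst + right-handed substrate → catalyst + right-handed product (k = 0.300 /M²/s)
    partner → decomposed reagent (k = 0.00120 /s)
    2 partner → homo dimer (k = 0.00430 /M/s)

At 40.0 min, with partner at 0 %, the two products in Tuesday's hold 44.5 % against my 45.6 %, and in Sunday's 51.8 % against my 51.8 %. On a neighbour of Tuesday's with 0.8 mol% of catalyst, the waste number gives a ratio of 0.787 and so 33.6 % used. That flask holds 31.4 % as the two products, keeps 27.4 % of left-handed substrate and 41.2 % of right-handed substrate, and ends at an excess of 20.1 %.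

(All runs were generated by integration from invented constants, noise included.)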